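The disconnection rests on the C4–H bond. The only stereocentre, C4, is a diaryl methine β to the lactone carbonyl C2 in ring B (the pyranone ring; ring A is the fused benzene ring), so it can be drawn back to the planar C3=C4 bond of a 4-phenylcoumarin. In one operation a chiral copper hydride adds hydride to one face of C4 and sets the (R) centre; no skeletal bond or ring is formed. The precursor is 5,7-dimethoxy-4-phenylcoumarin: its methyl ethers are small beside C4, inert to hydride and stable to Lewis acid. Afterwards C8 is benzoylated, the ethers are cleaved, and the prenyl group is delivered from O5 to C6 by Claisen rearrangement.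

Key step: step 3

Numbering: coumarin numbering (O1, C2 … C8a) is used for every bicyclic compound.

Assumption: (R)-DTBM-SEGPHOS is written for the ligand enantiomer whose copper hydride attacks the Si face of C4 (priorities C4a > phenyl > C3), which gives (R). If the complex prefers the Re face, (S)-DTBM-SEGPHOS is used and nothing else changes.

Remark: once ring A is unsymmetrical (from step 4 on), hydrolysis of the lactone while O5 is free could let it re-close on O5 instead of O1. Steps 5, 7 and 8 therefore use no added hydroxide, alkoxide or amine nucleophile; without prior hydrolysis O5 cannot reach C2.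

Step 1
Reactants: 1 phloroglucinol; 2 ethyl benzoylacetate
Product: 3 5,7-dihydroxy-4-phenylcoumarin
Conditions: CF3CO2H, 75 °C
Reagents that add atoms: none
Why: Pechmann condensation, in which acid promotes transesterification of the β-keto ester onto a phenol oxygen and closure of the ketone carbon onto the ortho carbon with loss of water, and the threefold symmetry of 1 allows only one coumarin.

Step 2
Reactants: 3 5,7-dihydroxy-4-phenylcoumarin
Product: 4 5,7-dimethoxy-4-phenylcoumarin
Conditions: MeI, K2CO3, acetone, reflux
Reagents that add atoms: iodomethane, CI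
Why: Williamson etherification of both phenoxides under anhydrous carbonate conditions that leave the coumarin lactone closed, giving the smallest possible ether next to C4.

Step 3
Reactants: 4 5,7-dimethoxy-4-phenylcoumarin
Product: 5 (4R)-5,7-dimethoxy-4-phenyl-3,4-dihydrocoumarin
Conditions: Cu(OAc)2·H2O (5 mol %), (R)-DTBM-SEGPHOS (5 mol %), (EtO)2MeSiH (1.5 equiv), t-BuOH (1.5 equiv), PhMe, rt
Reagents that add atoms: none
Why: The silane reduces Cu(OAc)2 to a bisphosphine-bound monovalent copper hydride, which coordinates the C3=C4 bond of ring B and transfers hydride to the β-carbon C4; the copper enolate is protonated at C3 by t-BuOH and the copper alkoxide is returned to the hydride by exchange with Si–H. The closest known reaction type is the copper hydride catalysed asymmetric conjugate reduction of β,β-disubstituted unsaturated esters and lactones, 4-arylcoumarins included. No ring is closed and no skeletal bond is made. The new C4 centre is under catalyst control, the ligand pocket selecting the Si face of C4, which gives (R). The step needs enantioface selectivity and 1,4- over 1,2-reduction; the two groups on C4 that the ligand must tell apart, coplanar ring A and the phenyl ring twisted out of plane by the C5 methoxy group, differ strongly, and 4 holds no ketone, halide or other activated alkene. The silane charge is kept near one equivalent so that the saturated lactone should not be reduced further.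

Step 4
Reactants: 5 (4R)-5,7-dimethoxy-4-phenyl-3,4-dihydrocoumarin; 6 benzoyl chloride
Product: 7 (4R)-8-benzoyl-5,7-dimethoxy-4-phenyl-3,4-dihydrocoumarin
Conditions: PhCOCl (1.2 equiv), AlCl3 (2.5 equiv), CH2Cl2, 0 °C → rt; cold 1 M HCl
Reagents that add atoms: none
Why: Friedel–Crafts acylation, in which the acylium ion should attack C8 (para to the C5 methoxy, ortho to the C7 methoxy, flanked by the tied-back ring oxygen) rather than C6 (ortho to both methoxy groups and shielded by their methyl groups), as is usual for electrophilic substitution of 5,7-dialkoxy benzopyranones, while the non-enolisable C4 methine is untouched.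

Step 5
Reactants: 7 (4R)-8-benzoyl-5,7-dimethoxy-4-phenyl-3,4-dihydrocoumarin
Product: 8 (4R)-8-benzoyl-5,7-dihydroxy-4-phenyl-3,4-dihydrocoumarin
Conditions: BBr3 (5 equiv), CH2Cl2, −78 → 0 °C; ice-water
Reagents that add atoms: none
Why: Boron tribromide ether cleavage, in which bromide attacks the methyl carbon of each boron-complexed ether while the aryl–oxygen bonds cannot be displaced, and a cold acidic quench frees both phenols without opening the lactone, so O1 stays the ring oxygen.

Step 6
Reactants: 9 2-methylbut-3-en-2-ol
Product: 10 tert-butyl 2-methylbut-3-en-2-yl carbonate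
Conditions: n-BuLi, THF, −78 °C; Boc2O, −78 °C → rt
Reagents that add atoms: di-tert-butyl dicarbonate, CC(C)(C)OC(=O)OC(=O)OC(C)(C)C
Why: Acylation of the lithium tertiary alkoxide by Boc2O gives the mixed carbonate, the usual ionisable precursor of a 1,1-dimethylallyl palladium complex.

Step 7
Reactants: 8 (4R)-8-benzoyl-5,7-dihydroxy-4-phenyl-3,4-dihydrocoumarin; 10 tert-butyl 2-methylbut-3-en-2-yl carbonate
Product: 11 (4R)-8-benzoyl-7-hydroxy-5-[(2-methylbut-3-en-2-yl)oxy]-4-phenyl-3,4-dihydrocoumarin
Conditions: Pd(PPh3)4 (5 mol %), 10 (1.1 equiv), THF, 0 °C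
Reagents that add atoms: none
Why: Tsuji–Trost decarboxylative O-allylation, in which zerovalent palladium ionises 10, the released tert-butoxide is quenched at once by the free 5-OH (the 7-OH is held in a hydrogen bond to the C8 ketone), and the phenoxide attacks the more substituted allyl terminus under kinetic control to give the tertiary ether; an ether formed at O7 instead would give the same product in step 8.

Step 8
Reactants: 11 (4R)-8-benzoyl-7-hydroxy-5-[(2-methylbut-3-en-2-yl)oxy]-4-phenyl-3,4-dihydrocoumarin
Product: 13 (4R)-8-benzoyl-5,7-dihydroxy-6-(3-methylbut-2-en-1-yl)-4-phenyl-3,4-dihydrocoumarin (the target), via ortho-dienone 12 (not isolated)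
Conditions: PhMe, 110 °C
Reagents that add atoms: none
Why: Aromatic Claisen rearrangement, in which the [3,3] shift joins the terminal CH2 of the 1,1-dimethylallyl ether to C6, the only unsubstituted carbon ortho to O5 (C4a is quaternary, the para carbon C8 carries the benzoyl group), so the inverted allyl unit becomes a normal prenyl group and enolisation of dienone 12 restores ring A without any reagent that could touch the alkene, the lactone or C4.

Compound list
1 | phloroglucinol (benzene-1,3,5-triol) | Oc1cc(O)cc(O)c1 | starting material
2 | ethyl benzoylacetate (ethyl 3-oxo-3-phenylpropanoate) | CCOC(=O)CC(=O)c1ccccc1 | starting material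
3 | 5,7-dihydroxy-4-phenylcoumarin | O=c1cc(-c2ccccc2)c2c(O)cc(O)cc2o1 | intermediate
4 | 5,7-dimethoxy-4-phenylcoumarin (key-step precursor) | O=c1cc(-c2ccccc2)c2c(OC)cc(OC)cc2o1 | intermediate
5 | (4R)-5,7-dimethoxy-4-phenyl-3,4-dihydrocoumarin (key-step product) | COc1cc2c(c(OC)c1)[C@@H](c1ccccc1)CC(=O)O2 | intermediate
6 | benzoyl chloride | O=C(Cl)c1ccccc1 | starting material
7 | (4R)-8-benzoyl-5,7-dimethoxy-4-phenyl-3,4-dihydrocoumarin | COc1cc(OC)c(C(=O)c2ccccc2)c2c1[C@@H](c1ccccc1)CC(=O)O2 | intermediate
8 | (4R)-8-benzoyl-5,7-dihydroxy-4-phenyl-3,4-dihydrocoumarin | Oc1cc(O)c(C(=O)c2ccccc2)c2c1[C@@H](c1ccccc1)CC(=O)O2 | intermediate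
9 | 2-methylbut-3-en-2-ol | CC(C)(O)C=C | starting material
10 | tert-butyl 2-methylbut-3-en-2-yl carbonate | C=CC(C)(C)OC(=O)OC(C)(C)C | intermediate
11 | (4R)-8-benzoyl-7-hydroxy-5-[(2-methylbut-3-en-2-yl)oxy]-4-phenyl-3,4-dihydrocoumarin (tertiary allyl ether on O5) | C=CC(C)(C)Oc1cc(O)c(C(=O)c2ccccc2)c2c1[C@@H](c1ccccc1)CC(=O)O2 | intermediate
12 | (4R)-8-benzoyl-7-hydroxy-6-(3-methylbut-2-en-1-yl)-4-phenyl-3,4-dihydro-2H-chromene-2,5(6H)-dione (ortho-dienone; C6 configuration not controlled and lost on enolisation) | CC(C)=CCC1C(O)=C(C(=O)c2ccccc2)C2=C(C1=O)[C@@H](c1ccccc1)CC(=O)O2 | intermediate (not isolated)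
13 | (4R)-8-benzoyl-5,7-dihydroxy-6-(3-methylbut-2-en-1-yl)-4-phenyl-3,4-dihydrocoumarin | CC(C)=CCc1c(O)c(C(=O)c2ccccc2)c2c(c1O)[C@@H](c1ccccc1)CC(=O)O2 | target

Total step count: 8. Longest linear sequence: 7 steps (1, 2, 3, 4, 5, 7, 8); step 6 is a one-step side branch.

Steps most likely to fail

Step 3. Hydride transfer to the hindered, electron-rich C4 (next to the C5 methoxy group) may be slow, face selectivity may be insufficient, or the saturated lactone carbonyl may be reduced further. The last is repaired by reoxidising the crude mixture with Ag2CO3 on Celite. The fallback makes the stereocentre by forming the C4–phenyl bond instead of the C4–H bond and sets out from 1. Condensation with ethyl propiolate (ZnCl2, 100 °C) should give 5,7-dihydroxycoumarin F1, and methylation (MeI, K2CO3, acetone) 5,7-dimethoxycoumarin F2. Rhodium-catalysed asymmetric 1,4-addition of phenylboronic acid (Hayashi–Miyaura reaction; [Rh(acac)(C2H4)2], the SEGPHOS enantiomer that gives (R), dioxane/H2O, 60 °C) then comes back to the route at 5.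

Step 4. Acylation may occur at C6 in competition with C8. (Lewis-acid loss of the C7 methyl group is harmless, since step 5 removes it anyway.) The fallback removes the regiochemical question by symmetry and sets out from 5. K2CO3 and MeI in MeOH/acetone at reflux should open the lactone and methylate the freed phenoxide to methyl (3R)-3-phenyl-3-(2,4,6-trimethoxyphenyl)propanoate F3, in which the two free ring carbons are equivalent. Benzoylation with 6 and AlCl3 then gives a single product, methyl (3R)-3-(3-benzoyl-2,4,6-trimethoxyphenyl)-3-phenylpropanoate F4. Excess BCl3 (CH2Cl2, 0 °C → rt) should cleave, under chelation by the ketone, only the two methyl ethers ortho to it. The phenol next to the side chain is then lactonised (TsOH, PhMe, 80 °C) to (4R)-8-benzoyl-7-hydroxy-5-methoxy-4-phenyl-3,4-dihydrocoumarin F5; the lactone can only close on the oxygen beside the ketone because the other ortho oxygen is still a methyl ether. BBr3 as in step 5 comes back to the route at 8.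

Step 7. The phenoxide may attack the unsubstituted allyl terminus, carbon may be allylated, or zerovalent palladium may re-ionise the tertiary ether and isomerise it to the linear prenyl ether. The fallback builds the same ether without an allyl–palladium intermediate and sets out from 8. Copper-catalysed propargylation with 3-chloro-3-methylbut-1-yne (CuCl2·2H2O cat., DBU, MeCN, 0 °C) should give (4R)-8-benzoyl-7-hydroxy-5-[(2-methylbut-3-yn-2-yl)oxy]-4-phenyl-3,4-dihydrocoumarin F6. Semihydrogenation (H2, Pd/CaCO3 poisoned with Pb(OAc)2, quinoline, EtOAc) comes back to the route at 11.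

Further compounds
F1 | step 3 | 5,7-dihydroxycoumarin | O=c1ccc2c(O)cc(O)cc2o1
F2 | step 3 | 5,7-dimethoxycoumarin | COc1cc(OC)c2ccc(=O)oc2c1
F3 | step 4 | methyl (3R)-3-phenyl-3-(2,4,6-trimethoxyphenyl)propanoate | COc1cc(OC)c(c(OC)c1)[C@@H](c1ccccc1)CC(=O)OC
F4 | step 4 | methyl (3R)-3-(3-benzoyl-2,4,6-trimethoxyphenyl)-3-phenylpropanoate | COc1cc(OC)c(c(OC)c1C(=O)c1ccccc1)[C@@H](c1ccccc1)CC(=O)OC
F5 | step 4 | (4R)-8-benzoyl-7-hydroxy-5-methoxy-4-phenyl-3,4-dihydrocoumarin | COc1cc(O)c(C(=O)c2ccccc2)c2c1[C@@H](c1ccccc1)CC(=O)O2
F6 | step 7 | (4R)-8-benzoyl-7-hydroxy-5-[(2-methylbut-3-yn-2-yl)oxy]-4-phenyl-3,4-dihydrocoumarin | C#CC(C)(C)Oc1cc(O)c(C(=O)c2ccccc2)c2c1[C@@H](c1ccccc1)CC(=O)O2
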